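Cuts: (a) the benzyl groups on O6 and O8; (b) the aryl ether bond O7–C6', which opens the seven-membered dioxepine; (c) the alkyl ether bond C5–O5, which parts tetrahydrochromone unit A from a 6'-bromo-7'-hydroxychromone unit B; (d) in unit A the pyranone bonds C4–C4a and O1–C8a (acylketene plus enol ether) and the carbocycle bond C4a–C5 (aldol).
Forward order of rings: cyclohexanone by Ferrier carbocyclisation of a glucose-derived enol ether, then the pyranone of A by hetero-Diels–Alder annulation; chromone B is made separately and attached through O5, and the dioxepine is closed last.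
Enabling feature: C7 is a secondary carbinol carbon between the oxygen-bearing C6 and C8, so no displacement is attempted there. O5 and O7 stand 1,3-cis on the cyclohexene ring of A, can both turn axial, and then span the neighbouring benzo-ring carbons C7' and C6' of B. O7–C6' can therefore be made at the sp2 carbon with the C7–O bond left intact.
Stereochemistry: C6, C7 and C8 are C2, C3 and C4 of D-glucose. C5 (glucose C1) is set in the Ferrier aldol event (hydroxyl axial) and inverted once in the Mitsunobu etherification. No other centre is created.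

Key step: step 14

Numbering: unit A is the 5,6,7,8-tetrahydrochromone (O1 to C8a) and unit B is the aromatic chromone (primed). Glucose carbons map as C1→C5, C2→C6, C3→C7, C4→C8, C5→C8a, C6→C4a.
Assumption: the SMILES is taken as drawn, that is (5R,6S,7R,8S) with O5 and O7 on one face of the carbocycle and O6 and O8 on the other. The sign (+) is taken to belong to this enantiomer, which D-glucose supplies. Compound 1, the benzaldehyde acetal of methyl α-D-glucopyranoside, is bought.

Step 1
Reactants: 1 methyl 4,6-O-[(R)-benzylidene]-α-D-glucopyranoside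
Product: 2 methyl 2-O-benzyl-4,6-O-[(R)-benzylidene]-α-D-glucopyranoside
Conditions: BnBr, Bu4NHSO4 (cat.), 5% aq NaOH, CH2Cl2, reflux
Reagents that add atoms: benzyl bromide, BrCc1ccccc1
Why: Phase-transfer Williamson etherification should alkylate the more acidic 2-OH next to the anomeric centre in preference to 3-OH, the minor regioisomer and the diether being removed by chromatography, and no stereocentre is touched.

Step 2
Reactants: 2 methyl 2-O-benzyl-4,6-O-[(R)-benzylidene]-α-D-glucopyranoside
Product: 3 methyl 2-O-benzyl-4,6-O-[(R)-benzylidene]-3-O-(4-methoxybenzyl)-α-D-glucopyranoside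
Conditions: NaH, PMBCl, Bu4NI (cat.), DMF, 0 °C → rt
Reagents that add atoms: 4-methoxybenzyl chloride, COc1ccc(CCl)cc1
Why: Williamson etherification of the only free hydroxyl places on O3 (the future O7) a group that can later be removed oxidatively beside benzyl ethers.

Step 3
Reactants: 3 methyl 2-O-benzyl-4,6-O-[(R)-benzylidene]-3-O-(4-methoxybenzyl)-α-D-glucopyranoside
Product: 4 methyl 2,4-di-O-benzyl-3-O-(4-methoxybenzyl)-α-D-glucopyranoside
Conditions: BH3·THF (1 M in THF), Cu(OTf)2 (5 mol %), rt; then Et3N, MeOH
Reagents that add atoms: none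
Why: In this regioselective reductive opening of a benzylidene acetal the activated borane binds the less hindered O6, so the C–O6 bond breaks, hydride reduces the oxocarbenium ion on O4 to the 4-O-benzyl ether and the primary 6-OH is freed, under conditions that PMB ethers tolerate.

Step 4
Reactants: 4 methyl 2,4-di-O-benzyl-3-O-(4-methoxybenzyl)-α-D-glucopyranoside
Product: 5 methyl 2,4-di-O-benzyl-6-deoxy-6-iodo-3-O-(4-methoxybenzyl)-α-D-glucopyranoside
Conditions: iodine, PPh3, imidazole, toluene, 70 °C
Reagents that add atoms: iodine, [I][I]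
Why: The Garegg–Samuelsson (Appel-type) iodination converts the single primary alcohol into the iodide through its oxyphosphonium salt without affecting any ring stereocentre.

Step 5
Reactants: 5 methyl 2,4-di-O-benzyl-6-deoxy-6-iodo-3-O-(4-methoxybenzyl)-α-D-glucopyranoside
Product: 6 methyl 2,4-di-O-benzyl-6-deoxy-3-O-(4-methoxybenzyl)-α-D-xylo-hex-5-enopyranoside
Conditions: KOtBu, THF, 0 °C → rt
Reagents that add atoms: none
Why: E2 dehydroiodination across C5–C6 is the standard entry to ether-protected 5-enopyranosides and removes only the C5 stereocentre, which is not needed.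

Step 6
Reactants: 6 methyl 2,4-di-O-benzyl-6-deoxy-3-O-(4-methoxybenzyl)-α-D-xylo-hex-5-enopyranoside
Product: 7 (2S,3R,4S,5S)-2,4-bis(benzyloxy)-5-hydroxy-3-[(4-methoxybenzyl)oxy]cyclohexan-1-one (three ether groups equatorial and all-trans; hydroxyl axial, cis to the neighbouring benzyloxy group)
Conditions: Hg(OCOCF3)2 (10 mol %), acetone–H2O 2:1, rt
Reagents that add atoms: water, O
Why: In the Ferrier carbocyclisation divalent mercury triggers hydroxymercuration of the enol ether, methanol is lost, and an intramolecular aldol addition closes C4a–C5 through a chair transition state that places the new hydroxyl axial, trans to the O3 substituent, as is the rule in the gluco series.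

Step 7
Reactants: 7 (2S,3R,4S,5S)-2,4-bis(benzyloxy)-5-hydroxy-3-[(4-methoxybenzyl)oxy]cyclohexan-1-one
Product: 8 5-O-triethylsilyl ether of 7
Conditions: TESCl, imidazole, CH2Cl2, 0 °C
Reagents that add atoms: chlorotriethylsilane, CC[Si](Cl)(CC)CC
Why: Silyl ether formation under weakly basic conditions masks the aldol hydroxyl without dehydrating the β-hydroxy ketone and gives a group that mild acid removes later.

Step 8
Reactants: 8 5-O-triethylsilyl ether of 7
Product: 9 trimethylsilyl enol ether of 8 with the C=C bond between the former carbonyl carbon and the CH2 carbon (future C8a=C4a), four stereocentres as in 8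
Conditions: LiN(iPr)2 and TMSCl premixed, THF, −78 °C, then 8; Et3N, cold aq NaHCO3; used without chromatography
Reagents that add atoms: chlorotrimethylsilane, C[Si](C)(C)Cl
Why: In this kinetic silyl enol ether formation with in situ quench the hindered amide removes the axial proton of the unsubstituted methylene carbon rather than the methine proton at the benzyloxy-bearing carbon, and the TMSCl already present traps the enolate at −78 °C before the β-silyloxy group can leave.

Step 9
Reactants: 10 2,2,6-trimethyl-4H-1,3-dioxin-4-one; 11 4-methoxybenzyl bromide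
Product: 12 6-[2-(4-methoxyphenyl)ethyl]-2,2-dimethyl-4H-1,3-dioxin-4-one
Conditions: LiN(iPr)2, THF–DMPU, −78 °C; then 11, −78 → −20 °C
Reagents that add atoms: none
Why: Vinylogous enolate alkylation of the dioxinone takes place at the γ-carbon (the 6-methyl group) with reactive benzylic halides, a well-used way to 6-(2-arylethyl)dioxinones.

Step 10
Reactants: 9 trimethylsilyl enol ether of 8; 12 6-[2-(4-methoxyphenyl)ethyl]-2,2-dimethyl-4H-1,3-dioxin-4-one
Product: 15 (5S,6S,7R,8S)-6,8-bis(benzyloxy)-5-hydroxy-7-[(4-methoxybenzyl)oxy]-2-[2-(4-methoxyphenyl)ethyl]-5,6,7,8-tetrahydro-4H-chromen-4-one, via acylketene 13 (not isolated), via silyloxy cycloadduct 14 (not isolated)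
Conditions: 12 (2 equiv, slow addition), toluene, 110 °C, acetone distilled off; then 1 M aq HCl, THF, rt
Reagents that add atoms: none
Why: Thermal retro-[4+2] of 12 releases acylketene 13, whose hetero-Diels–Alder reaction with the electron-rich enol ether joins the ketene carbon to C4a and the acyl oxygen to C8a, and mild acid then ionises the ketal-type C8a–OSiMe3 bond, forms the γ-pyranone by loss of H-4a and cleaves the TES ether, so the two transient centres vanish while C5 to C8 stay untouched.

Step 11
Reactants: 16 1-(5-bromo-2,4-dihydroxyphenyl)ethanone; 17 3-phenylpropanoyl chloride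
Product: 19 6-bromo-7-hydroxy-2-(2-phenylethyl)-4H-chromen-4-one, via 1,3-diketone 18 (not isolated)
Conditions: LiN(SiMe3)2 (4.2 equiv), THF, −78 → −10 °C; 17, −78 °C → rt; aq HCl; crude 18, H2SO4 (cat.), AcOH, 95 °C
Reagents that add atoms: none
Why: In the lithium bis(phenoxide) enolate the enolate carbon is the most nucleophilic site, so a Claisen-type C-acylation should give the 1,3-diketone without phenol protection, and acid-catalysed cyclodehydration through the ortho hydroxyl then closes the chromone and leaves the 7-OH free.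

Step 12
Reactants: 15 (5S,6S,7R,8S)-5-hydroxy tetrahydrochromone A; 19 6-bromo-7-hydroxy-2-(2-phenylethyl)-4H-chromen-4-one
Product: 20 (5R,6S,7R,8S)-6,8-bis(benzyloxy)-5-{[6-bromo-4-oxo-2-(2-phenylethyl)-4H-chromen-7-yl]oxy}-7-[(4-methoxybenzyl)oxy]-2-[2-(4-methoxyphenyl)ethyl]-5,6,7,8-tetrahydro-4H-chromen-4-one
Conditions: PPh3, DIAD, THF, 0 °C → rt
Reagents that add atoms: none
Why: In this Mitsunobu etherification the acidic bromophenol 19 protonates the betaine readily and its weakly basic phenoxide displaces the axial oxyphosphonium group at C5 from the opposite face (SN2, 5S to 5R), which sets O5 trans to O6 and cis to O7, the same outcome that attack anti to the C6 benzyloxy group would give if the pathway were partly ionised.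

Step 13
Reactants: 20 5-O-aryl 7-O-PMB tetrahydrochromone
Product: 21 (5R,6R,7R,8S)-6,8-bis(benzyloxy)-5-{[6-bromo-4-oxo-2-(2-phenylethyl)-4H-chromen-7-yl]oxy}-7-hydroxy-2-[2-(4-methoxyphenyl)ethyl]-5,6,7,8-tetrahydro-4H-chromen-4-one (same spatial arrangement as 20; the C6 descriptor changes only through the priority rules)
Conditions: DDQ, CH2Cl2–pH 7 buffer, 0 °C
Reagents that add atoms: none
Why: Oxidative PMB cleavage by DDQ proceeds by hydride abstraction to an oxygen-stabilised benzylic cation that water hydrolyses, whereas the benzyl ethers, the aryl bromide, both pyranone rings and the 4-methoxyphenethyl chain, which has no oxygen on its benzylic carbon, react far more slowly.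

Step 14
Reactants: 21 7-hydroxy 5-O-(6'-bromochromon-7'-yl) tetrahydrochromone
Product: 22 6,8-di-O-benzyl ether of the target: unit A (5R,6S,7R,8S) with benzyloxy groups at C6 and C8, O5 bound to C7' and O7 bound to C6' of 2-(2-phenylethyl)chromone B
Conditions: CuI (20 mol %), 3,4,7,8-tetramethyl-1,10-phenanthroline (40 mol %), Cs2CO3 (2 equiv), 4 Å molecular sieves, degassed toluene (0.01 M), 110 °C, argon
Reagents that add atoms: none
Why: Carbonate and the phenanthroline-ligated monovalent copper turn the C7 hydroxyl into a copper alkoxide, the adjacent C6'–Br bond adds oxidatively to give a trivalent copper aryl alkoxide inside an eight-membered metallacycle, and C–O reductive elimination forms O7–C6' and regenerates monovalent copper. The closest known reaction type is the intramolecular Ullmann-type O-arylation of secondary alcohols with aryl bromides, which is established for benzo-fused seven-membered ethers. The single ring closed is the seven-membered 1,5-benzodioxepine (O5, C5, C6, C7, O7, C6', C7'); it closes by ipso substitution of bromide at the sp2 carbon C6', and this makes C5 and C7 the bridgeheads of a bicyclo[4.3.1] cage with C6 as the one-atom bridge. No stereocentre is formed and none is at risk from the bond-forming event, because the C7–O7 bond is never broken and C7 keeps the configuration of glucose C3. The step needs cyclisation to beat intermolecular coupling, and the substrate secures this through the 1,3-cis placement of O5 and O7, which allows a half-chair with both oxygens axial (favoured at C5 by the peri C4 carbonyl) in which O7 sits above C6'; high dilution supports it. It also needs site selectivity and chemoselectivity: copper can insert only at C6', where the bromine was placed before the fragments were joined, O6 and O8 are blocked as benzyl ethers so that no six-membered dioxane can form, and the sparingly soluble base in toluene keeps free alkoxide too scarce for ipso attack at C7' or for deprotonation at C8 with loss of an aryloxy group.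

Step 15
Reactants: 22 6,8-di-O-benzyl ether of the target
Product: 23 (+)-4'-methoxyaquisinenone G, (5R,6S,7R,8S)
Conditions: H2 (1 atm), Pd(OH)2/C, EtOAc–MeOH, rt, stopped when 22 is consumed
Reagents that add atoms: none
Why: Catalytic hydrogenolysis should cleave the two O-benzyl groups, whose phenyl rings bind to palladium easily, much faster than it touches the tetrasubstituted C4a=C8a bond buried in the cage, the vinylogous-ester C2=C3 bonds or the aryl ethers, and no stereocentre is involved.

Compound list
1 | methyl 4,6-O-[(R)-benzylidene]-α-D-glucopyranoside | CO[C@H]1O[C@@H]2CO[C@@H](c3ccccc3)O[C@H]2[C@H](O)[C@H]1O | starting material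
2 | methyl 2-O-benzyl-4,6-O-[(R)-benzylidene]-α-D-glucopyranoside | CO[C@H]1O[C@@H]2CO[C@@H](c3ccccc3)O[C@H]2[C@H](O)[C@H]1OCc1ccccc1 | intermediate
3 | methyl 2-O-benzyl-4,6-O-[(R)-benzylidene]-3-O-(4-methoxybenzyl)-α-D-glucopyranoside | CO[C@H]1O[C@@H]2CO[C@@H](c3ccccc3)O[C@H]2[C@H](OCc2ccc(OC)cc2)[C@H]1OCc1ccccc1 | intermediate
4 | methyl 2,4-di-O-benzyl-3-O-(4-methoxybenzyl)-α-D-glucopyranoside | CO[C@H]1O[C@H](CO)[C@@H](OCc2ccccc2)[C@H](OCc2ccc(OC)cc2)[C@H]1OCc1ccccc1 | intermediate
5 | methyl 2,4-di-O-benzyl-6-deoxy-6-iodo-3-O-(4-methoxybenzyl)-α-D-glucopyranoside | CO[C@H]1O[C@H](CI)[C@@H](OCc2ccccc2)[C@H](OCc2ccc(OC)cc2)[C@H]1OCc1ccccc1 | intermediate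
6 | methyl 2,4-di-O-benzyl-6-deoxy-3-O-(4-methoxybenzyl)-α-D-xylo-hex-5-enopyranoside | CO[C@H]1OC(=C)[C@@H](OCc2ccccc2)[C@H](OCc2ccc(OC)cc2)[C@H]1OCc1ccccc1 | intermediate
7 | (2S,3R,4S,5S)-2,4-bis(benzyloxy)-5-hydroxy-3-[(4-methoxybenzyl)oxy]cyclohexan-1-one | O=C1C[C@H](O)[C@H](OCc2ccccc2)[C@@H](OCc2ccc(OC)cc2)[C@@H]1OCc1ccccc1 | intermediate
8 | 5-O-triethylsilyl ether of 7 | O=C1C[C@H](O[Si](CC)(CC)CC)[C@H](OCc2ccccc2)[C@@H](OCc2ccc(OC)cc2)[C@@H]1OCc1ccccc1 | intermediate
9 | trimethylsilyl enol ether of 8 (C=C toward the former CH2 carbon) | C[Si](C)(C)OC1=C[C@H](O[Si](CC)(CC)CC)[C@H](OCc2ccccc2)[C@@H](OCc2ccc(OC)cc2)[C@@H]1OCc1ccccc1 | intermediate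
10 | 2,2,6-trimethyl-4H-1,3-dioxin-4-one | CC1=CC(=O)OC(C)(C)O1 | starting material
11 | 4-methoxybenzyl bromide | COc1ccc(CBr)cc1 | starting material
12 | 6-[2-(4-methoxyphenyl)ethyl]-2,2-dimethyl-4H-1,3-dioxin-4-one | COc1ccc(CCC2=CC(=O)OC(C)(C)O2)cc1 | intermediate
13 | 5-(4-methoxyphenyl)-3-oxopent-1-en-1-one (acylketene) | COc1ccc(CCC(=O)C=C=O)cc1 | intermediate
14 | hetero-Diels–Alder adduct, 8a-(trimethylsilyloxy)-4a,5,6,7,8,8a-hexahydrochromen-4-one with 5-OTES, 6-OBn, 7-OPMB, 8-OBn (C4a and C8a not defined, both lost in the same pot) | COc1ccc(CCC2=CC(=O)C3[C@H](O[Si](CC)(CC)CC)[C@H](OCc4ccccc4)[C@@H](OCc4ccc(OC)cc4)[C@H](OCc4ccccc4)C3(O[Si](C)(C)C)O2)cc1 | intermediate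
15 | (5S,6S,7R,8S)-6,8-bis(benzyloxy)-5-hydroxy-7-[(4-methoxybenzyl)oxy]-2-[2-(4-methoxyphenyl)ethyl]-5,6,7,8-tetrahydro-4H-chromen-4-one | COc1ccc(CCc2cc(=O)c3c(o2)[C@@H](OCc2ccccc2)[C@H](OCc2ccc(OC)cc2)[C@@H](OCc2ccccc2)[C@H]3O)cc1 | intermediate
16 | 1-(5-bromo-2,4-dihydroxyphenyl)ethanone | CC(=O)c1cc(Br)c(O)cc1O | starting material
17 | 3-phenylpropanoyl chloride | O=C(Cl)CCc1ccccc1 | starting material
18 | 1-(5-bromo-2,4-dihydroxyphenyl)-5-phenylpentane-1,3-dione | O=C(CCc1ccccc1)CC(=O)c1cc(Br)c(O)cc1O | intermediate
19 | 6-bromo-7-hydroxy-2-(2-phenylethyl)-4H-chromen-4-one | O=c1cc(CCc2ccccc2)oc2cc(O)c(Br)cc12 | intermediate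
20 | (5R,6S,7R,8S)-6,8-bis(benzyloxy)-5-{[6-bromo-4-oxo-2-(2-phenylethyl)-4H-chromen-7-yl]oxy}-7-[(4-methoxybenzyl)oxy]-2-[2-(4-methoxyphenyl)ethyl]-5,6,7,8-tetrahydro-4H-chromen-4-one | COc1ccc(CCc2cc(=O)c3c(o2)[C@@H](OCc2ccccc2)[C@H](OCc2ccc(OC)cc2)[C@@H](OCc2ccccc2)[C@@H]3Oc2cc3oc(CCc4ccccc4)cc(=O)c3cc2Br)cc1 | intermediate
21 | (5R,6R,7R,8S)-6,8-bis(benzyloxy)-5-{[6-bromo-4-oxo-2-(2-phenylethyl)-4H-chromen-7-yl]oxy}-7-hydroxy-2-[2-(4-methoxyphenyl)ethyl]-5,6,7,8-tetrahydro-4H-chromen-4-one | COc1ccc(CCc2cc(=O)c3c(o2)[C@@H](OCc2ccccc2)[C@H](O)[C@@H](OCc2ccccc2)[C@@H]3Oc2cc3oc(CCc4ccccc4)cc(=O)c3cc2Br)cc1 | intermediate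
22 | 6,8-di-O-benzyl-4'-methoxyaquisinenone G | COc1ccc(CCc2cc(=O)c3c(o2)[C@@H](OCc2ccccc2)[C@@H]2Oc4cc5c(=O)cc(CCc6ccccc6)oc5cc4O[C@H]3[C@@H]2OCc2ccccc2)cc1 | intermediate
23 | (+)-4'-methoxyaquisinenone G | COc1ccc(CCc2cc(=O)c3c(o2)[C@@H](O)[C@@H]2Oc4cc5c(=O)cc(CCc6ccccc6)oc5cc4O[C@H]3[C@@H]2O)cc1 | target

Total step count: 15. Longest linear sequence: 13 steps from 1 (steps 1–8, 10, 12–15).

Steps most likely to fail

Step 14.
- What may go wrong: the closure can lose out to four processes.
  - Base-induced deprotonation at C8, with expulsion of the C7 oxygen and aromatisation.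
  - Hydrodebromination.
  - An O5-to-O7 aryl shift by ipso attack at the carbonyl-activated C7'.
  - Intermolecular coupling, if the all-axial half-chair is too thinly populated at the temperature that copper needs for an aryl bromide.
- Fallback (sets out from 21, returns at 22): the polarity at C6' is reversed, so the same O7–C6' bond forms at room temperature without carbonate. Miyaura borylation of 21 (B2pin2, Pd(dppf)Cl2, KOAc, dioxane, 80 °C) should give the 6'-pinacolboronate F1. KHF2 in aqueous MeOH should convert it into the potassium 6'-trifluoroborate F2. An intramolecular Chan–Lam coupling (Cu(OAc)2·H2O, DMAP, 4 Å molecular sieves, O2, CH2Cl2, rt), a protocol known for aryl trifluoroborates and secondary aliphatic alcohols, should then close the dioxepine to 22.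

Step 8 (and with it the annulation of step 10).
- What may go wrong: the axial silyloxy group is aligned with the enolate π system, so E1cB loss of silanolate to the cyclohexenone may outrun silylation. Deprotonation on the benzyloxy side would scramble C8. The crowded trisubstituted enol ether may also react more slowly with the acylketene than the acylketene dimerises.
- Fallback (sets out from 8, returns at 15): a covalent boron enolate replaces the lithium enolate, and an aldol, oxidation and cycloisomerisation sequence replaces the cycloaddition. Commercial 4-(4-methoxyphenyl)but-1-yne is formylated (nBuLi, then DMF, THF, −78 °C) to 5-(4-methoxyphenyl)pent-2-ynal F3. Ketone 8 with Cy2BCl and Et3N (Et2O, −78 → 0 °C) should give the dicyclohexylboron enolate F4 on the methylene side, as α-alkoxy ketones enolise away from the alkoxy-bearing carbon under these conditions. Addition to F3 at −78 °C and oxidative work-up (H2O2, pH 7 buffer, MeOH) should give the aldol adduct F5. Dess–Martin periodinane should oxidise it to the 2-alkynoyl ketone F6, which is held as a hydrogen-bonded enol. Ph3PAuNTf2 (cat., CH2Cl2) should induce 6-endo-dig addition of the enol oxygen to the ynone to give the 5-O-triethylsilyl pyranone F7, and 1 M aq HCl in THF frees 15.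

Step 12.
- What may go wrong: substitution at C5 is crowded by the peri carbonyl and the C6 benzyloxy group. The oxyphosphonium salt may therefore persist, undergo anti elimination toward C6 followed by aromatisation, or ionise with loss of stereospecificity.
- Fallback (sets out from 15, returns at 20): acid-catalysed alkylation of the phenol replaces the redox condensation. Cl3CCN with catalytic DBU (CH2Cl2, 0 °C) should give the 5-O-trichloroacetimidate F8. Catalytic TMSOTf with 19 (CH2Cl2, −40 °C) should ionise F8 to the C5 cation, which is delocalised over C4a=C8a–O1. The phenol should capture this cation anti to the C6 benzyloxy group, giving the 5,6-trans ether 20 whatever the configuration of the leaving group.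

Further compounds
F1 | step 14 | 6'-(4,4,5,5-tetramethyl-1,3,2-dioxaborolan-2-yl) analogue of 21 | COc1ccc(CCc2cc(=O)c3c(o2)[C@@H](OCc2ccccc2)[C@H](O)[C@@H](OCc2ccccc2)[C@@H]3Oc2cc3oc(CCc4ccccc4)cc(=O)c3cc2B2OC(C)(C)C(C)(C)O2)cc1
F2 | step 14 | potassium 6'-trifluoroborate analogue of 21 | COc1ccc(CCc2cc(=O)c3c(o2)[C@@H](OCc2ccccc2)[C@H](O)[C@@H](OCc2ccccc2)[C@@H]3Oc2cc3oc(CCc4ccccc4)cc(=O)c3cc2[B-](F)(F)F)cc1.[K+]
F3 | step 8 | 5-(4-methoxyphenyl)pent-2-ynal | COc1ccc(CCC#CC=O)cc1
F4 | step 8 | dicyclohexylboron enolate of 8 | C1CCC(CC1)B(OC1=C[C@H](O[Si](CC)(CC)CC)[C@H](OCc2ccccc2)[C@@H](OCc2ccc(OC)cc2)[C@@H]1OCc1ccccc1)C1CCCCC1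
F5 | step 8 | aldol adduct of 8 and F3 (new centres at C4a and the carbinol carbon not defined, both lost later) | O=C1C(C(O)C#CCCc2ccc(OC)cc2)[C@H](O[Si](CC)(CC)CC)[C@H](OCc2ccccc2)[C@@H](OCc2ccc(OC)cc2)[C@@H]1OCc1ccccc1
F6 | step 8 | 2-[5-(4-methoxyphenyl)pent-2-ynoyl] derivative of 8 (drawn as the diketone) | O=C1C(C(=O)C#CCCc2ccc(OC)cc2)[C@H](O[Si](CC)(CC)CC)[C@H](OCc2ccccc2)[C@@H](OCc2ccc(OC)cc2)[C@@H]1OCc1ccccc1
F7 | step 8 | 5-O-triethylsilyl ether of 15 | COc1ccc(CCc2cc(=O)c3c(o2)[C@@H](OCc2ccccc2)[C@H](OCc2ccc(OC)cc2)[C@@H](OCc2ccccc2)[C@H]3O[Si](CC)(CC)CC)cc1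
F8 | step 12 | 5-O-(2,2,2-trichloroacetimidate) of 15 | COc1ccc(CCc2cc(=O)c3c(o2)[C@@H](OCc2ccccc2)[C@H](OCc2ccc(OC)cc2)[C@@H](OCc2ccccc2)[C@H]3OC(=N)C(Cl)(Cl)Cl)cc1
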